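The target is cut at the two bonds that join its halves within ring A (O–CH and CH(isobutyl)–CH): an o-quinone methide of quinolone A adds to the C3=C4 alkene of pyran ring B of veprisine (8) in an exo, enantioselective hetero-Diels–Alder reaction. Ring B itself (O1, C2(CH3)2, C3, C4, C4a, C10b) is grown in the key step from a 2-isopropenyl-2,3-dihydrofuran (6): zerovalent palladium opens the allylic C–O bond, β-hydride loss gives a diene, and 6π-oxa-electrocyclisation re-closes oxygen onto the former isopropenyl carbon. The step exploits the fact that O1–C2(CH3)2 of ring B is an allylic ether carbon in the ring-contracted isomer, and it unveils the dienophile.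

Key step: step 4

Assumption: 2,3-dimethoxy-N-methylaniline (1) is taken as a catalogue compound; if not stocked it is one reductive N-methylation away from 2,3-dimethoxyaniline.

Step 1
Reactants: 1 2,3-dimethoxy-N-methylaniline; 2 diethyl malonate
Product: 3 4-hydroxy-7,8-dimethoxy-1-methylquinolin-2(1H)-one
Conditions: Ph2O, 250 °C, ethanol distilled off
Reagents that add atoms: none
Why: Thermal malonate condensation (amide formation, then intramolecular acylation at C6, the only free position ortho to nitrogen) should give the 4-hydroxy-2-quinolone with the methoxy groups at C7 and C8; no stereocentre.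

Step 2
Reactants: 3 4-hydroxy-7,8-dimethoxy-1-methylquinolin-2(1H)-one; 4 3-methylbut-2-en-1-yl acetate
Product: 5 4-hydroxy-7,8-dimethoxy-1-methyl-3-(3-methylbut-2-en-1-yl)quinolin-2(1H)-one
Conditions: Pd(PPh3)4 (5 mol %), THF, 60 °C
Reagents that add atoms: none
Why: Tsuji–Trost allylation: zerovalent palladium ionises 4 to the 1,1-dimethyl-π-allyl complex and the soft C3 carbon of 3 attacks its unsubstituted terminus, which should give the linear C-prenyl compound with acetate as the only base; no stereocentre.

Step 3
Reactants: 5 4-hydroxy-7,8-dimethoxy-1-methyl-3-(3-methylbut-2-en-1-yl)quinolin-2(1H)-one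
Product: 6 racemic 6,7-dimethoxy-5-methyl-2-(prop-1-en-2-yl)-2,3-dihydrofuro[3,2-c]quinolin-4(5H)-one
Conditions: Pd(OCOCF3)2 (10 mol %), pyridine (40 mol %), 3 Å MS, O2 (1 atm), toluene, 80 °C
Reagents that add atoms: none
Why: Wacker-type oxidative cyclisation: 5-exo oxypalladation of the trisubstituted alkene by the C4 hydroxyl places divalent palladium on the tertiary carbon, from which β-hydride elimination toward a methyl group should give the isopropenyl dihydrofuran while oxygen re-oxidises the metal; the new stereocentre forms as a racemate, which is harmless because step 4 destroys it.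

Step 4
Reactants: 6 racemic 6,7-dimethoxy-5-methyl-2-(prop-1-en-2-yl)-2,3-dihydrofuro[3,2-c]quinolin-4(5H)-one
Product: 8 veprisine (7,8-dimethoxy-2,2,6-trimethyl-2H-pyrano[3,2-c]quinolin-5(6H)-one), via dienyl hydroxyquinolone 7 (not isolated)
Conditions: Pd(PPh3)4 (5 mol %), PhCO2H (20 mol %), toluene, 100 °C
Reagents that add atoms: none
Why: Zerovalent palladium ionises the allylic C2–O bond of the dihydrofuran (the 4-quinolonyl oxide leaves as a vinylogous carboxylate), and β-hydride loss from the benzylic CH2 should give the conjugated dienyl hydroxyquinolone 7. Proton transfer from the C4 hydroxyl to the diene terminus (acid-mediated, or a 1,7-hydrogen shift) then gives the dienone tautomer, which closes by disrotatory 6π-oxa-electrocyclisation through the C4 oxygen onto the former isopropenyl carbon; this is the only ring closed, it forms the O–C(CH3)2 bond, and the ring grows from five to six atoms as the oxygen moves from CH to C(CH3)2. The closest known reaction types are the palladium-catalysed 1,4-elimination of allylic esters and aryl ethers to 1,3-dienes, the dienone-to-2H-pyran electrocyclisation that follows Knoevenagel condensation of 4-hydroxyquinolones with 3-methylbut-2-enal, and the alkali isomerisation of 2-isopropenyl-2,3-dihydrobenzofurans to 2,2-dimethylchromenes. No stereocentre is formed and the one in 6 is destroyed. The step needs elimination to win over re-closure to the five- or seven-membered allyl ether, which should hold because those closures are reversible under the catalyst whereas diene formation and the electrocyclisation are not reversed at 100 °C. It also needs closure through the C4 oxygen and not the lactam oxygen, which the ketone-like C4 carbonyl of the 2,4-dione tautomer secures by being the better heterotriene terminus than the amide carbonyl.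

Step 5
Reactants: 3 4-hydroxy-7,8-dimethoxy-1-methylquinolin-2(1H)-one; 9 3-methylbutanal; 10 sodium 4-methylbenzenesulfinate
Product: 11 racemic 4-hydroxy-7,8-dimethoxy-1-methyl-3-[3-methyl-1-(4-methylbenzenesulfonyl)butyl]quinolin-2(1H)-one
Conditions: HCO2H–H2O (1:1), 25 °C
Reagents that add atoms: none
Why: Three-component condensation: the Knoevenagel-type quinone methide formed from 3 and 9 is trapped by sulfinate in a sulfa-Michael addition, which should store it as a bench-stable sulfone and exclude double addition of 3; the stereocentre is racemic and is erased in step 6.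

Step 6
Reactants: 11 racemic 4-hydroxy-7,8-dimethoxy-1-methyl-3-[3-methyl-1-(4-methylbenzenesulfonyl)butyl]quinolin-2(1H)-one; 8 veprisine
Product: 13 target CNP0275598.1 (2R 3S 4S in the numbering of pyran ring A), via quinone methide 12 (not isolated)
Conditions: Cu(OTf)2 (10 mol %), tBu-box (11 mol %, enantiomer as required for 13), 2,6-lutidine (1.2 equiv), 4 Å MS, CH2Cl2, −20 °C
Reagents that add atoms: none
Why: Base-induced loss of sulfinate frees quinone methide 12, whose 2,4-dicarbonyl unit binds the chiral divalent copper complex in a bidentate way and undergoes an inverse-electron-demand hetero-Diels–Alder reaction with the electron-rich C3=C4 alkene of 8 (C3 to the methide carbon, the C4 oxygen of the methide to benzylic C4): suprafacial addition fixes the cis ring fusion, the exo transition state (isobutyl anti to the C(CH3)2 group) should place isobutyl trans to C(CH3)2, and the ligand shields one face of the methide carbon so that it becomes S, the first assignment showing which ligand enantiomer furnishes this sense.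

Compound list
1 | 2,3-dimethoxy-N-methylaniline | CNc1cccc(OC)c1OC | starting material
2 | diethyl malonate | CCOC(=O)CC(=O)OCC | starting material
3 | 4-hydroxy-7,8-dimethoxy-1-methylquinolin-2(1H)-one | COc1ccc2c(O)cc(=O)n(C)c2c1OC | intermediate
4 | 3-methylbut-2-en-1-yl acetate (prenyl acetate) | CC(C)=CCOC(C)=O | starting material
5 | 4-hydroxy-7,8-dimethoxy-1-methyl-3-(3-methylbut-2-en-1-yl)quinolin-2(1H)-one | COc1ccc2c(O)c(CC=C(C)C)c(=O)n(C)c2c1OC | intermediate
6 | racemic 6,7-dimethoxy-5-methyl-2-(prop-1-en-2-yl)-2,3-dihydrofuro[3,2-c]quinolin-4(5H)-one | COc1ccc2c(c1OC)n(C)c(=O)c1c2OC(C(C)=C)C1 | intermediate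
7 | 4-hydroxy-7,8-dimethoxy-1-methyl-3-[(1E)-3-methylbuta-1,3-dien-1-yl]quinolin-2(1H)-one | COc1ccc2c(O)c(/C=C/C(C)=C)c(=O)n(C)c2c1OC | intermediate
8 | veprisine, 7,8-dimethoxy-2,2,6-trimethyl-2H-pyrano[3,2-c]quinolin-5(6H)-one | COc1ccc2c(c1OC)n(C)c(=O)c1c2OC(C)(C)C=C1 | intermediate
9 | 3-methylbutanal | CC(C)CC=O | starting material
10 | sodium 4-methylbenzenesulfinate | [Na+].[O-]S(=O)c1ccc(C)cc1 | starting material
11 | racemic 4-hydroxy-7,8-dimethoxy-1-methyl-3-[3-methyl-1-(4-methylbenzenesulfonyl)butyl]quinolin-2(1H)-one | COc1ccc2c(O)c(C(CC(C)C)S(=O)(=O)c3ccc(C)cc3)c(=O)n(C)c2c1OC | intermediate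
12 | 7,8-dimethoxy-1-methyl-3-(3-methylbutylidene)quinoline-2,4(1H,3H)-dione, isobutyl anti to the C4 carbonyl | COc1ccc2C(=O)/C(=C/CC(C)C)C(=O)N(C)c2c1OC | intermediate
13 | CNP0275598.1: cis-fused adduct in which O1 and C4 of a 4-isobutyl-3,4-dihydro-2H-pyrano[3,2-c]quinolin-5-one (ring A; C4 S, C3 S, C2 R) are joined through C3 and C2 to C3 and C4 of a 2,2-dimethyl-3,4-dihydro-2H-pyrano[3,2-c]quinolin-5-one (ring B), both quinolones 7,8-dimethoxy-N-methyl | COc1ccc2c3c(c(=O)n(C)c2c1OC)[C@@H](CC(C)C)[C@H]1[C@@H](O3)c2c(c3ccc(OC)c(OC)c3n(C)c2=O)OC1(C)C | target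

Total step count: 6. Longest linear sequence: 5 steps (steps 1, 2, 3, 4 and 6); step 5 is a one-step branch from 3.

Steps most likely to fail

Step 4. The π-allyl intermediate may re-close to the five- or seven-membered allyl ether faster than it eliminates. The diene may also be lost to Diels–Alder dimerisation, or the final closure may take place through the lactam oxygen. The fallback sets out from 5 and comes back at 8. Epoxidation of 5 with mCPBA gives the prenyl epoxide F1, which should cyclise in the 5-exo mode to the hydroxyisopropyl dihydrofuran F2. Heating F2 with aqueous NaOH in ethanol should re-open it through the epoxide and the quinolone oxide and re-close at the tertiary carbon, the dihydrofuro-to-dihydropyrano rearrangement of this alkaloid class, to give the ring-expanded 3-hydroxy-2,2-dimethyl dihydropyran F3. Mesylation to the mesylate F4 and elimination with DBU toward the benzylic hydrogen should then give 8.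

Step 6. The uncatalysed cycloaddition may compete with the copper-bound pathway, and facial or exo selectivity may be too low. The fallback sets out from 11 and 8 and comes back at 13. The cycloaddition is run without metal (K2CO3, toluene, 60 °C) to give the racemic exo adduct, a 1:1 mixture by definition of 13 and the mirror image of 13 F5, and the enantiomers are separated by preparative chromatography on a chiral stationary phase.

Step 3. Oxypalladation may take the 6-endo course, or may involve the lactam oxygen, instead of the 5-exo course through the C4 hydroxyl. The fallback sets out from 3 and comes back at 6, replacing steps 2 and 3. Alkylation of 3 with (E)-1,4-dibromo-2-methylbut-2-ene (K2CO3, acetone) at the less hindered CH2Br should give the C3-alkylated allylic bromide F6 (not isolated). Its C4 oxygen should then close the dihydrofuran by 5-exo SN2′ displacement, which leaves the isopropenyl group on C2.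

Further compounds
F1 | step 4 | racemic 3-[(3,3-dimethyloxiran-2-yl)methyl]-4-hydroxy-7,8-dimethoxy-1-methylquinolin-2(1H)-one | COc1ccc2c(O)c(CC3OC3(C)C)c(=O)n(C)c2c1OC
F2 | step 4 | racemic 2-(2-hydroxypropan-2-yl)-6,7-dimethoxy-5-methyl-2,3-dihydrofuro[3,2-c]quinolin-4(5H)-one | COc1ccc2c(c1OC)n(C)c(=O)c1c2OC(C(C)(C)O)C1
F3 | step 4 | racemic 3-hydroxy-7,8-dimethoxy-2,2,6-trimethyl-3,4-dihydro-2H-pyrano[3,2-c]quinolin-5(6H)-one | COc1ccc2c(c1OC)n(C)c(=O)c1c2OC(C)(C)C(O)C1
F4 | step 4 | racemic 7,8-dimethoxy-2,2,6-trimethyl-5-oxo-3,4,5,6-tetrahydro-2H-pyrano[3,2-c]quinolin-3-yl methanesulfonate | COc1ccc2c(c1OC)n(C)c(=O)c1c2OC(C)(C)C(OS(C)(=O)=O)C1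
F5 | step 6 | mirror image of 13 (2S 3R 4R in the numbering of pyran ring A) | COc1ccc2c3c(c(=O)n(C)c2c1OC)[C@H](CC(C)C)[C@@H]1[C@H](O3)c2c(c3ccc(OC)c(OC)c3n(C)c2=O)OC1(C)C
F6 | step 3 | 3-[(2E)-4-bromo-3-methylbut-2-en-1-yl]-4-hydroxy-7,8-dimethoxy-1-methylquinolin-2(1H)-one | COc1ccc2c(O)c(C/C=C(\C)CBr)c(=O)n(C)c2c1OC
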